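**Retrosynthetic overview** (chromene numbering: O1, C2, C3, C4, C4a, C5–C8, C8a)
1. Last operations: C-acylation of C6 with the isovaleryl group, after fluoride removes the masks on O5 and C6.
2. Pyran ring and the C4a stereocentre: O1–C2 bond by group-selective 6-endo opening of one of two identical (S)-epoxy arms on C4a by O8a; the other arm is deoxygenated back to prenyl and the C3 hydroxyl is eliminated to C3=C4.
3. Carbocycle: C7–C8 and C8a–C4a are formed in one operation from a lithium ynolate (C8/C8a, oxygen on C8a; made in the flask from a dibromomethyl ketone) and a silyl vinylketene (C7–C6–C5–C4a) by C-acylation and 6π electrocyclisation.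
4. Enabling feature: ring C4a–C8a is a dearomatised phloroglucinol in which the O–C7–C8(prenyl)=C8a–O unit lies next to the fully substituted C4a, so the ring closure cannot end in a phenol.
5. The vinylketene comes from 4π opening of a 2-silyl-3-alkoxycyclobutenone, itself from bis(prenyl)ketene and a silyl ynol ether; ring order: cyclobutenone (temporary), carbocycle, pyran.

Key step: step 7

Remark: ethyl 4-methylpent-3-enoate and the L-fructose-derived enantiomer of the Shi ketone are taken as purchasable; the Shi facial sense for a CH2–CH=CMe2 unit is assigned from the spiro transition-state model.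

Step 1
Reactants: 1 diethyl malonate; 2 prenyl bromide
Product: 3 diethyl 2,2-bis(3-methylbut-2-en-1-yl)propanedioate
Conditions: NaH (2.2 equiv), 2 (2.2 equiv), THF, 0 → 25 °C
Reagents that add atoms: none
Why: Double C-alkylation of the malonate enolate by SN2 displacement at the primary allylic bromide (malonic ester synthesis); no stereocentre.

Step 2
Reactants: 3 diethyl 2,2-bis(3-methylbut-2-en-1-yl)propanedioate
Product: 5 5-methyl-2-(3-methylbut-2-en-1-yl)hex-4-enoic acid, via diacid 4 (not isolated)
Conditions: KOH, EtOH/H2O, reflux; HCl (aq), 0 °C; pyridine, 115 °C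
Reagents that add atoms: potassium hydroxide, [K+].[OH-]
Why: Saponification and thermal decarboxylation of the disubstituted malonic acid (malonic ester synthesis); pyridine buffers the acid so that the prenyl alkenes are not protonated.

Step 3
Reactants: 6 2-(trimethylsilyl)ethanol; 7 trichloroethylene
Product: 10 triethyl{[2-(trimethylsilyl)ethoxy]ethynyl}silane, via dichlorovinyl ether 8 (not isolated), via lithium alkynide 9 (not isolated)
Conditions: KH, THF, 0 °C; 7, 25 °C; n-BuLi (2.5 equiv), –78 → –40 °C; Et3SiCl, –78 → 0 °C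
Reagents that add atoms: chlorotriethylsilane, CC[Si](Cl)(CC)CC
Why: Ynol ether synthesis by the dichlorovinyl ether route (alkoxide addition–elimination on trichloroethylene, then dehydrochlorination and chlorine–lithium exchange to the lithium alkoxyacetylide, then C-silylation); the 2-(trimethylsilyl)ethyl group is chosen because fluoride can remove it at the end.

Step 4
Reactants: 5 5-methyl-2-(3-methylbut-2-en-1-yl)hex-4-enoic acid; 10 triethyl{[2-(trimethylsilyl)ethoxy]ethynyl}silane
Product: 13 4,4-bis(3-methylbut-2-en-1-yl)-2-(triethylsilyl)-3-[2-(trimethylsilyl)ethoxy]cyclobut-2-en-1-one, via acid chloride 11 (not isolated), via ketene 12 (not isolated)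
Conditions: (COCl)2, cat. DMF, CH2Cl2, 0 → 25 °C; evaporate; 10, Et3N, PhMe, 60 °C
Reagents that add atoms: none
Why: Dehydrochlorination gives the dialkylketene, which should undergo the polar [2+2] cycloaddition of ketenes with ynol ethers; the ketene carbonyl carbon bonds to the silicon-bearing alkyne carbon because the developing positive charge sits on the oxygen-bearing carbon, so silicon ends on C2 and the alkoxy group on C3 of the cyclobutenone.

Step 5
Reactants: 13 4,4-bis(3-methylbut-2-en-1-yl)-2-(triethylsilyl)-3-[2-(trimethylsilyl)ethoxy]cyclobut-2-en-1-one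
Product: 14 4,4-bis{[(2S)-3,3-dimethyloxiran-2-yl]methyl}-2-(triethylsilyl)-3-[2-(trimethylsilyl)ethoxy]cyclobut-2-en-1-one
Conditions: L-fructose-derived Shi ketone (0.6 equiv), Oxone (2KHSO5·KHSO4·K2SO4), K2CO3, Bu4NHSO4, MeCN/(MeO)2CH2/aq. buffer, 0 °C
Reagents that add atoms: Oxone (active component potassium peroxymonosulfate), [K+].[O-]S(=O)(=O)OO
Why: Shi asymmetric epoxidation: the dioxirane of the ketone catalyst transfers oxygen to each electron-rich trisubstituted alkene through the spiro transition state, the L-fructose-derived catalyst setting (S) at each new CH–O centre, while the electron-poor tetrasubstituted ring alkene is left alone; reacting twice in one molecule should divert most of the minor enantiomer into a separable diastereomer.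

Step 6
Reactants: 15 ethyl 4-methylpent-3-enoate
Product: 17 1,1-dibromo-5-methylhex-4-en-2-one, via tetrahedral adduct 16 (not isolated)
Conditions: CH2Br2 (1.2 equiv), Li(TMP) (lithium 2,2,6,6-tetramethylpiperidide, 1.2 equiv), THF, –90 °C; 15, –90 °C; AcOH in THF, –90 → 0 °C
Reagents that add atoms: dibromomethane, BrCBr
Why: Dibromomethyllithium, made in the flask from CH2Br2 and Li(TMP), adds to the ester carbonyl to give the tetrahedral lithium alkoxide 16, which should persist at –90 °C and collapse to the dibromomethyl ketone only on the cold acidic quench (first stage of the Kowalski ester homologation, stopped at the ketone), so that the ynolate can later be made free of lithium ethoxide; the hemiketal carbon of 16 becomes the carbonyl carbon, so no stereocentre is carried on.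

Step 7
Reactants: 14 4,4-bis{[(2S)-3,3-dimethyloxiran-2-yl]methyl}-2-(triethylsilyl)-3-[2-(trimethylsilyl)ethoxy]cyclobut-2-en-1-one; 17 1,1-dibromo-5-methylhex-4-en-2-one
Product: 22 6,6-bis{[(2S)-3,3-dimethyloxiran-2-yl]methyl}-3-hydroxy-2-(3-methylbut-2-en-1-yl)-4-(triethylsilyl)-5-[2-(trimethylsilyl)ethoxy]cyclohexa-2,4-dien-1-one, via vinylketene 18 (not isolated), via dibromoenolate 19 (not isolated), via ynolate 20 (not isolated), via oxidodienylketene 21 (not isolated)
Conditions: flask A: 14, PhMe, 90 °C; flask B: 17, LiN(SiMe3)2 (1.05 equiv), THF, –78 °C, then n-BuLi (1.05 equiv), –78 → 0 °C; B into A at –78 → 0 °C; AcOH, –78 °C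
Reagents that add atoms: none
Why: Proposed new method: heating should open the 2-silylcyclobutenone by conrotatory 4π electrocyclic ring opening to the silyl-stabilised vinylketene 18, while in a second flask ketone 17 is deprotonated at its CHBr2 carbon to dibromoenolate 19 and bromine–lithium exchange with 1,2-shift of the prenyl group gives ynolate 20 (second stage of the Kowalski homologation); the carbon terminus of 20 (future C8) then acylates at the ketene carbon of 18 (future C7) on the side away from SiEt3, giving the 3-oxido-dienylketene 21, whose 6π electrocyclisation joins the new ketene carbon (C8a) to the fully substituted diene terminus (C4a). The closest known reaction is the benzannulation of (trialkylsilyl)vinylketenes with lithium ynolates, here interrupted before aromatisation, and the ring-closing event is the thermal reverse of the photochemical opening of 6,6-disubstituted cyclohexa-2,4-dienones. The carbocycle is closed in the disrotatory 6π mode; no other ring forms, and because C4a carries two carbon substituents the product cannot tautomerise to a phenol and should appear directly at the dearomatised oxidation level of the target. No stereocentre is created: C4a becomes quaternary but bears two identical (S)-epoxy arms, so neither the alkene geometry of 18 nor the face of ring closure has a stereochemical consequence, which is the reason for the twofold-symmetric precursor; the two epoxide centres are only carried along. The selectivities needed are C- over O-acylation of the ynolate, attack at the ketene carbon in preference to the epoxides, and the cisoid enolate geometry; they are secured by the carbon-centred reactivity of ynolates toward ketenes, by preforming the far more electrophilic ketene, using an ynolate solution that holds no alkoxide and keeping the anionic stage below 0 °C, and by the bulky silyl group, which suppresses ketene dimerisation and steers the ynolate to the vinyl side. Regiochemistry is fixed by polarity, since the nucleophilic prenyl-bearing carbon can only bond to the ketene carbon and the oxygen-bearing carbon then becomes the ketene that closes onto C4a.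

Step 8
Reactants: 22 6,6-bis{[(2S)-3,3-dimethyloxiran-2-yl]methyl}-3-hydroxy-2-(3-methylbut-2-en-1-yl)-4-(triethylsilyl)-5-[2-(trimethylsilyl)ethoxy]cyclohexa-2,4-dien-1-one
Product: 23 (3S,4aS)-4a-{[(2S)-3,3-dimethyloxiran-2-yl]methyl}-3-hydroxy-2,2-dimethyl-8-(3-methylbut-2-en-1-yl)-6-(triethylsilyl)-5-[2-(trimethylsilyl)ethoxy]-2,3,4,4a-tetrahydro-7H-chromen-7-one
Conditions: (±)-camphorsulfonic acid (10 mol %), CH2Cl2, –40 → 0 °C; Et3N
Reagents that add atoms: none
Why: Acid-catalysed epoxide-opening cyclisation (6-endo, Markovnikov at the CMe2 carbon) by the enol oxygen on C8a, the only free oxygen within reach because O5 is masked; the step chooses between the two diastereotopic epoxy arms and so creates the C4a stereocentre, since only one arm lets O8a attack C2 in line with the breaking C–O bond through a chair with the C3 oxygen equatorial, and with (S)-epoxides that arm should give the C4a configuration of the target while C3 keeps its configuration.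

Step 9
Reactants: 23 (3S,4aS)-4a-{[(2S)-3,3-dimethyloxiran-2-yl]methyl}-3-hydroxy-2,2-dimethyl-8-(3-methylbut-2-en-1-yl)-6-(triethylsilyl)-5-[2-(trimethylsilyl)ethoxy]-2,3,4,4a-tetrahydro-7H-chromen-7-one
Product: 24 (3S,4aR)-3-hydroxy-2,2-dimethyl-4a,8-bis(3-methylbut-2-en-1-yl)-6-(triethylsilyl)-5-[2-(trimethylsilyl)ethoxy]-2,3,4,4a-tetrahydro-7H-chromen-7-one
Conditions: MeReO3 (5 mol %), PPh3 (1.5 equiv), PhMe, 50 °C
Reagents that add atoms: none
Why: Rhenium-catalysed oxygen-atom transfer from the remaining epoxide to PPh3 (epoxide deoxygenation) should restore the prenyl alkene under neutral conditions that leave the alcohol, the enol ethers and the silyl groups alone; the C4a descriptor changes only because the substituent priorities change.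

Step 10
Reactants: 24 (3S,4aR)-3-hydroxy-2,2-dimethyl-4a,8-bis(3-methylbut-2-en-1-yl)-6-(triethylsilyl)-5-[2-(trimethylsilyl)ethoxy]-2,3,4,4a-tetrahydro-7H-chromen-7-one
Product: 25 (4aR)-2,2-dimethyl-4a,8-bis(3-methylbut-2-en-1-yl)-6-(triethylsilyl)-5-[2-(trimethylsilyl)ethoxy]-2,4a-dihydro-7H-chromen-7-one
Conditions: Burgess reagent (MeO2C–N(–)–SO2–N(+)Et3), PhMe, 60 °C
Reagents that add atoms: none
Why: Burgess dehydration by syn elimination of the sulfamate ester; C2 is quaternary, so the alkene can only form between C3 and C4, and the non-ionising conditions should leave C4a and the vinylogous esters untouched.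

Step 11
Reactants: 25 (4aR)-2,2-dimethyl-4a,8-bis(3-methylbut-2-en-1-yl)-6-(triethylsilyl)-5-[2-(trimethylsilyl)ethoxy]-2,4a-dihydro-7H-chromen-7-one
Product: 26 (4aR)-7-hydroxy-2,2-dimethyl-4a,8-bis(3-methylbut-2-en-1-yl)-2,4a-dihydro-5H-chromen-5-one
Conditions: Bu4NF (3 equiv), THF, 0 → 25 °C; NH4Cl (aq)
Reagents that add atoms: none
Why: Fluoride attacks the silicon of the 2-(trimethylsilyl)ethyl group, which fragments to ethene and the vinylogous carboxylate (C5 carbonyl unmasked), and the C6 silyl group, then on the central carbon of a 1,3-diketonate, is cleaved as well; C4a is not enolisable and keeps its configuration.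

Step 12
Reactants: 26 (4aR)-7-hydroxy-2,2-dimethyl-4a,8-bis(3-methylbut-2-en-1-yl)-2,4a-dihydro-5H-chromen-5-one; 27 3-methylbutanoic acid
Product: 29 (4aR)-7-hydroxy-2,2-dimethyl-4a,8-bis(3-methylbut-2-en-1-yl)-6-(3-methylbutanoyl)-2,4a-dihydro-5H-chromen-5-one, via enol ester 28 (not isolated)
Conditions: N,N'-dicyclohexylcarbodiimide, 4-(dimethylamino)pyridine (1.2 equiv), CH2Cl2, 0 → 25 °C
Reagents that add atoms: none
Why: Carbodiimide-mediated O-acylation of the cyclic 1,3-dione enol followed by the aminopyridine-mediated O-to-C acyl shift to C6, the only carbon between two carbonyl groups; the chelated acyl-dione enol is the thermodynamic product.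

**Compound list**
1 | diethyl malonate | CCOC(=O)CC(=O)OCC | starting material
2 | prenyl bromide (1-bromo-3-methylbut-2-ene) | CC(C)=CCBr | starting material
3 | diethyl 2,2-bis(3-methylbut-2-en-1-yl)propanedioate | CCOC(=O)C(CC=C(C)C)(CC=C(C)C)C(=O)OCC | intermediate
4 | 2,2-bis(3-methylbut-2-en-1-yl)propanedioic acid | OC(=O)C(CC=C(C)C)(CC=C(C)C)C(=O)O | intermediate (not isolated)
5 | 5-methyl-2-(3-methylbut-2-en-1-yl)hex-4-enoic acid | CC(C)=CCC(CC=C(C)C)C(=O)O | intermediate
6 | 2-(trimethylsilyl)ethanol | C[Si](C)(C)CCO | starting material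
7 | trichloroethylene | ClC=C(Cl)Cl | starting material
8 | {2-[(E)-1,2-dichloroethenoxy]ethyl}(trimethyl)silane | C[Si](C)(C)CCO/C(Cl)=C\Cl | intermediate (not isolated)
9 | lithium [2-(trimethylsilyl)ethoxy]ethynide | [Li]C#COCC[Si](C)(C)C | intermediate (not isolated)
10 | triethyl{[2-(trimethylsilyl)ethoxy]ethynyl}silane | CC[Si](CC)(CC)C#COCC[Si](C)(C)C | intermediate
11 | 5-methyl-2-(3-methylbut-2-en-1-yl)hex-4-enoyl chloride | CC(C)=CCC(CC=C(C)C)C(Cl)=O | intermediate (not isolated)
12 | 5-methyl-2-(3-methylbut-2-en-1-yl)hexa-1,4-dien-1-one (bis(prenyl)ketene) | CC(C)=CCC(=C=O)CC=C(C)C | intermediate (not isolated)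
13 | 4,4-bis(3-methylbut-2-en-1-yl)-2-(triethylsilyl)-3-[2-(trimethylsilyl)ethoxy]cyclobut-2-en-1-one | O=C1C([Si](CC)(CC)CC)=C(OCC[Si](C)(C)C)C1(CC=C(C)C)CC=C(C)C | intermediate
14 | 4,4-bis{[(2S)-3,3-dimethyloxiran-2-yl]methyl}-2-(triethylsilyl)-3-[2-(trimethylsilyl)ethoxy]cyclobut-2-en-1-one | O=C1C([Si](CC)(CC)CC)=C(OCC[Si](C)(C)C)C1(C[C@@H]2OC2(C)C)C[C@@H]3OC3(C)C | intermediate
15 | ethyl 4-methylpent-3-enoate | CCOC(=O)CC=C(C)C | starting material
16 | lithium 1,1-dibromo-2-ethoxy-5-methylhex-4-en-2-olate (tetrahedral adduct, racemic) | [Li+].[O-]C(OCC)(CC=C(C)C)C(Br)Br | intermediate (not isolated)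
17 | 1,1-dibromo-5-methylhex-4-en-2-one | O=C(CC=C(C)C)C(Br)Br | intermediate
18 | 5-[(2S)-3,3-dimethyloxiran-2-yl]-4-{[(2S)-3,3-dimethyloxiran-2-yl]methyl}-2-(triethylsilyl)-3-[2-(trimethylsilyl)ethoxy]penta-1,3-dien-1-one | O=C=C([Si](CC)(CC)CC)C(OCC[Si](C)(C)C)=C(C[C@@H]1OC1(C)C)C[C@@H]2OC2(C)C | intermediate (not isolated)
19 | lithium 1,1-dibromo-5-methylhexa-1,4-dien-2-olate | [Li+].[O-]C(CC=C(C)C)=C(Br)Br | intermediate (not isolated)
20 | lithium 5-methylhex-4-en-1-yn-1-olate | [Li+].[O-]C#CCC=C(C)C | intermediate (not isolated)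
21 | lithium (3Z)-7-[(2S)-3,3-dimethyloxiran-2-yl]-6-{[(2S)-3,3-dimethyloxiran-2-yl]methyl}-2-(3-methylbut-2-en-1-yl)-1-oxo-4-(triethylsilyl)-5-[2-(trimethylsilyl)ethoxy]hepta-1,3,5-trien-3-olate | [Li+].O=C=C(CC=C(C)C)/C([O-])=C(/[Si](CC)(CC)CC)C(OCC[Si](C)(C)C)=C(C[C@@H]1OC1(C)C)C[C@@H]2OC2(C)C | intermediate (not isolated)
22 | 6,6-bis{[(2S)-3,3-dimethyloxiran-2-yl]methyl}-3-hydroxy-2-(3-methylbut-2-en-1-yl)-4-(triethylsilyl)-5-[2-(trimethylsilyl)ethoxy]cyclohexa-2,4-dien-1-one | O=C1C(CC=C(C)C)=C(O)C([Si](CC)(CC)CC)=C(OCC[Si](C)(C)C)C1(C[C@@H]2OC2(C)C)C[C@@H]3OC3(C)C | intermediate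
23 | (3S,4aS)-4a-{[(2S)-3,3-dimethyloxiran-2-yl]methyl}-3-hydroxy-2,2-dimethyl-8-(3-methylbut-2-en-1-yl)-6-(triethylsilyl)-5-[2-(trimethylsilyl)ethoxy]-2,3,4,4a-tetrahydro-7H-chromen-7-one | CC(C)=CCC1=C2OC(C)(C)[C@@H](O)C[C@@]2(C[C@@H]3OC3(C)C)C(OCC[Si](C)(C)C)=C([Si](CC)(CC)CC)C1=O | intermediate
24 | (3S,4aR)-3-hydroxy-2,2-dimethyl-4a,8-bis(3-methylbut-2-en-1-yl)-6-(triethylsilyl)-5-[2-(trimethylsilyl)ethoxy]-2,3,4,4a-tetrahydro-7H-chromen-7-one | CC(C)=CCC1=C2OC(C)(C)[C@@H](O)C[C@@]2(CC=C(C)C)C(OCC[Si](C)(C)C)=C([Si](CC)(CC)CC)C1=O | intermediate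
25 | (4aR)-2,2-dimethyl-4a,8-bis(3-methylbut-2-en-1-yl)-6-(triethylsilyl)-5-[2-(trimethylsilyl)ethoxy]-2,4a-dihydro-7H-chromen-7-one | CC(C)=CCC1=C2OC(C)(C)C=C[C@@]2(CC=C(C)C)C(OCC[Si](C)(C)C)=C([Si](CC)(CC)CC)C1=O | intermediate
26 | (4aR)-7-hydroxy-2,2-dimethyl-4a,8-bis(3-methylbut-2-en-1-yl)-2,4a-dihydro-5H-chromen-5-one | CC(C)=CCC1=C2OC(C)(C)C=C[C@@]2(CC=C(C)C)C(=O)C=C1O | intermediate
27 | 3-methylbutanoic acid (isovaleric acid) | CC(C)CC(=O)O | starting material
28 | (4aR)-2,2-dimethyl-4a,8-bis(3-methylbut-2-en-1-yl)-5-oxo-4a,5-dihydro-2H-chromen-7-yl 3-methylbutanoate | CC(C)=CCC1=C2OC(C)(C)C=C[C@@]2(CC=C(C)C)C(=O)C=C1OC(=O)CC(C)C | intermediate (not isolated)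
29 | (4aR)-7-hydroxy-2,2-dimethyl-4a,8-bis(3-methylbut-2-en-1-yl)-6-(3-methylbutanoyl)-2,4a-dihydro-5H-chromen-5-one | CC(C)=CCC1=C2OC(C)(C)C=C[C@@]2(CC=C(C)C)C(=O)C(C(=O)CC(C)C)=C1O | target

**Step count**
Total: 12 steps. Longest linear sequence: 10 steps (1, 2, 4, 5, 7, 8, 9, 10, 11, 12); steps 3 and 6 are side branches.

**Steps most likely to fail**

Step 7 (proposed new method). The cyclobutenone may not open far enough to accumulate the vinylketene (ring–chain equilibrium on the side of the vinylogous ester). Ketone 17 may be deprotonated at C3 instead of at the CHBr2 carbon. The ynolate may be consumed by the epoxides or the cyclobutenone carbonyl, or the adduct may not reach the cisoid geometry needed for ring closure. The fallback is the thermal Danheiser benzannulation of a cyclobutenone with a siloxyalkyne, in which no anion meets the epoxides or the ketene. It stops at the cyclohexa-2,4-dienone when C4 of the cyclobutenone is disubstituted and gives the same ring constitution by a [2+2]/4π/6π sequence. It sets out from 5, 9 and 17 and comes back at 26. Quenching 9 with water instead of Et3SiCl should give [2-(ethynyloxy)ethyl](trimethyl)silane F1. Acid 5 (as 11, Et3N, PhMe, 60 °C) and F1 should give 4,4-bis(3-methylbut-2-en-1-yl)-3-[2-(trimethylsilyl)ethoxy]cyclobut-2-en-1-one F2, and epoxidation under the conditions of step 5 should give 4,4-bis{[(2S)-3,3-dimethyloxiran-2-yl]methyl}-3-[2-(trimethylsilyl)ethoxy]cyclobut-2-en-1-one F3. Separately, 17 is taken through 19 to ynolate 20 with LiN(SiMe3)2 and n-BuLi as in step 7, and O-silylation with iPr3SiCl at 0 °C should give triisopropyl[(5-methylhex-4-en-1-yn-1-yl)oxy]silane F4. Heating F3 with F4 in PhMe at 100 °C should give 6,6-bis{[(2S)-3,3-dimethyloxiran-2-yl]methyl}-2-(3-methylbut-2-en-1-yl)-3-[(triisopropylsilyl)oxy]-5-[2-(trimethylsilyl)ethoxy]cyclohexa-2,4-dien-1-one F5. K2CO3 in MeOH at 0 °C should free the enol, giving the 4-desilyl analogue of 22 F6. The conditions of steps 8, 9 and 10 should then give in turn the 6-desilyl analogue of 23 F7, the 6-desilyl analogue of 24 F8 and the 6-desilyl analogue of 25 F9, and Bu4NF converts F9 into 26.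

Step 8. The closure may take the five-membered (5-exo) course instead of the six-membered one, or may discriminate poorly between the two epoxy arms. The fallback fixes ring size and group selection through selenium and also replaces steps 9 and 10. It sets out from 13 and 17 and comes back at 25. Because phenylselenide opens the epoxide at C3 with inversion, the enantiomeric epoxides are needed: 13 with the ordinary D-fructose-derived Shi ketone should give the (R,R)-bis-epoxide enantiomer of 14 F10. The conditions of step 7, with 17 as the ynolate source, should give the enantiomer of 22 F11. (PhSe)2, NaBH4, EtOH should then give 3-hydroxy-6,6-bis[(2S)-3-hydroxy-3-methyl-2-(phenylselanyl)butyl]-2-(3-methylbut-2-en-1-yl)-4-(triethylsilyl)-5-[2-(trimethylsilyl)ethoxy]cyclohexa-2,4-dien-1-one F12. Camphorsulfonic acid in CH2Cl2 ionises a tertiary alcohol with selenium participation; O8a opens the seleniranium ion at CMe2 under the same chair control and should give the 3-(phenylselanyl) analogue of 23 whose second arm is still the hydroxy selenide F13. MeSO2Cl, Et3N should return that arm to prenyl by reductive elimination, giving the 3-(phenylselanyl) analogue of 24 F14. H2O2, pyridine, 0 °C (selenoxide syn elimination, possible only toward C4) should give 25.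

Step 10. The elimination may be sluggish at the hindered carbinol next to the quaternary C2, or ionisation with participation of the ring oxygen may contract the pyran. The fallback changes the oxidation level instead of eliminating water. It sets out from 24 and comes back at 25. Dess–Martin periodinane should give the 3-oxo analogue of 24 F15. KN(SiMe3)2 and N-(5-chloropyridin-2-yl)triflimide at –78 °C should give the C3 enol triflate of that ketone F16; only C4 is enolisable. Pd(OAc)2, PPh3, Bu3N, HCO2H, DMF, 60 °C (triflate reduction) should give 25.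

**Further compounds**
F1 | step 7 | [2-(ethynyloxy)ethyl](trimethyl)silane | C#COCC[Si](C)(C)C
F2 | step 7 | 4,4-bis(3-methylbut-2-en-1-yl)-3-[2-(trimethylsilyl)ethoxy]cyclobut-2-en-1-one | O=C1C=C(OCC[Si](C)(C)C)C1(CC=C(C)C)CC=C(C)C
F3 | step 7 | 4,4-bis{[(2S)-3,3-dimethyloxiran-2-yl]methyl}-3-[2-(trimethylsilyl)ethoxy]cyclobut-2-en-1-one | O=C1C=C(OCC[Si](C)(C)C)C1(C[C@@H]2OC2(C)C)C[C@@H]3OC3(C)C
F4 | step 7 | triisopropyl[(5-methylhex-4-en-1-yn-1-yl)oxy]silane | CC(C)=CCC#CO[Si](C(C)C)(C(C)C)C(C)C
F5 | step 7 | 6,6-bis{[(2S)-3,3-dimethyloxiran-2-yl]methyl}-2-(3-methylbut-2-en-1-yl)-3-[(triisopropylsilyl)oxy]-5-[2-(trimethylsilyl)ethoxy]cyclohexa-2,4-dien-1-one | O=C1C(CC=C(C)C)=C(O[Si](C(C)C)(C(C)C)C(C)C)C=C(OCC[Si](C)(C)C)C1(C[C@@H]2OC2(C)C)C[C@@H]3OC3(C)C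
F6 | step 7 | 4-desilyl analogue of 22 (H in place of SiEt3) | O=C1C(CC=C(C)C)=C(O)C=C(OCC[Si](C)(C)C)C1(C[C@@H]2OC2(C)C)C[C@@H]3OC3(C)C
F7 | step 7 | 6-desilyl analogue of 23 (H in place of SiEt3 at C6) | CC(C)=CCC1=C2OC(C)(C)[C@@H](O)C[C@@]2(C[C@@H]3OC3(C)C)C(OCC[Si](C)(C)C)=CC1=O
F8 | step 7 | 6-desilyl analogue of 24 (H in place of SiEt3 at C6) | CC(C)=CCC1=C2OC(C)(C)[C@@H](O)C[C@@]2(CC=C(C)C)C(OCC[Si](C)(C)C)=CC1=O
F9 | step 7 | 6-desilyl analogue of 25 (H in place of SiEt3 at C6) | CC(C)=CCC1=C2OC(C)(C)C=C[C@@]2(CC=C(C)C)C(OCC[Si](C)(C)C)=CC1=O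
F10 | step 8 | 4,4-bis{[(2R)-3,3-dimethyloxiran-2-yl]methyl}-2-(triethylsilyl)-3-[2-(trimethylsilyl)ethoxy]cyclobut-2-en-1-one (enantiomer of 14) | O=C1C([Si](CC)(CC)CC)=C(OCC[Si](C)(C)C)C1(C[C@H]2OC2(C)C)C[C@H]3OC3(C)C
F11 | step 8 | 6,6-bis{[(2R)-3,3-dimethyloxiran-2-yl]methyl}-3-hydroxy-2-(3-methylbut-2-en-1-yl)-4-(triethylsilyl)-5-[2-(trimethylsilyl)ethoxy]cyclohexa-2,4-dien-1-one (enantiomer of 22) | O=C1C(CC=C(C)C)=C(O)C([Si](CC)(CC)CC)=C(OCC[Si](C)(C)C)C1(C[C@H]2OC2(C)C)C[C@H]3OC3(C)C
F12 | step 8 | 3-hydroxy-6,6-bis[(2S)-3-hydroxy-3-methyl-2-(phenylselanyl)butyl]-2-(3-methylbut-2-en-1-yl)-4-(triethylsilyl)-5-[2-(trimethylsilyl)ethoxy]cyclohexa-2,4-dien-1-one | O=C1C(CC=C(C)C)=C(O)C([Si](CC)(CC)CC)=C(OCC[Si](C)(C)C)C1(C[C@H]([Se]c2ccccc2)C(C)(C)O)C[C@H]([Se]c3ccccc3)C(C)(C)O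
F13 | step 8 | 3-(phenylselanyl) analogue of 23 (equatorial PhSe at C3 in place of OH) carrying a (2S)-3-hydroxy-3-methyl-2-(phenylselanyl)butyl arm on C4a | CC(C)=CCC1=C2OC(C)(C)[C@@H]([Se]c3ccccc3)C[C@@]2(C[C@H]([Se]c4ccccc4)C(C)(C)O)C(OCC[Si](C)(C)C)=C([Si](CC)(CC)CC)C1=O
F14 | step 8 | 3-(phenylselanyl) analogue of 24 (PhSe at C3 in place of OH) | CC(C)=CCC1=C2OC(C)(C)[C@@H]([Se]c3ccccc3)C[C@@]2(CC=C(C)C)C(OCC[Si](C)(C)C)=C([Si](CC)(CC)CC)C1=O
F15 | step 10 | 3-oxo analogue of 24 (ketone at C3) | CC(C)=CCC1=C2OC(C)(C)C(=O)C[C@@]2(CC=C(C)C)C(OCC[Si](C)(C)C)=C([Si](CC)(CC)CC)C1=O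
F16 | step 10 | C3 enol triflate of F15 (3-[(trifluoromethanesulfonyl)oxy] analogue of 25) | CC(C)=CCC1=C2OC(C)(C)C(OS(=O)(=O)C(F)(F)F)=C[C@@]2(CC=C(C)C)C(OCC[Si](C)(C)C)=C([Si](CC)(CC)CC)C1=O
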